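(The numbers in the tables come from a simulation with constants of no real substance; the scatter is artificial.)

After the first reading of each earlier run, the sum of intermediate and target holds nearly still. The west run stands at 10.5%, call it S, at 12.0 h, and the south-east run, with about half the free catalyst, stands at 11.0% at 6.00 h.

common to all: second catalyst 3.7 mM
- west: substrate 37 mM; partner 37 mM; free catalyst 0.37 mM; run made earlier
- south-east: substrate 37 mM; partner 37 mM; free catalyst 0.18 mM; run made earlier
- Thursday's: substrate 37 mM (fed, over 16.0 h); partner 37.0 mM; free catalyst 0.37 mM; a stirred flask in which substrate is dosed at a steady rate over 16.0 h without added volume, worked up at 20 h; time 20 h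
- Saturday's: substrate 37 mM; partner 37.0 mM; free catalyst 0.37 mM; a tube with plug flow, the mixed feed as stated, residence time 20 h; time 20 h
- Wednesday's: substrate 37 mM; partner 37.0 mM; free catalyst 0.37 mM; a closed flask charged with all of it at once and left for 20 h; time 20 h
- Tuesday's: substrate 37 mM; partner 37.0 mM; free catalyst 0.37 mM; a single well-mixed tank run continuously and read at steady state, 20 h in it on average

| run | time / h | intermediate / % | target / % |
|---|---|---|---|
| west | 1.00 | 8.4 | 1.4 |
| west | 1.50 | 8.9 | 2.3 |
| west | 2.50 | 7.6 | 2.5 |
| west | 4.00 | 5.9 | 3.5 |
| west | 8.00 | 5.2 | 4.9 |
| west | 12.0 | 3.8 | 6.7 |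
| south-east | 0.417 | 6.7 | 0 |
| south-east | 1.33 | 8.5 | 1.3 |
| south-east | 2.00 | 8.3 | 1.4 |
| south-east | 3.00 | 7.5 | 2.0 |
| south-east | 5.00 | 6.6 | 4.2 |
| south-east | 6.00 | 6.6 | 4.4 |

(each reading ± 0.5 percentage points)

- the stated concentrations are those of everything mixed, before any reaction; amounts are the same in each set-up
- the feed brings no volume worth counting
- the earlier runs were made in a closed, stirred flask

1. the set-up with the highest amount of intermediate at the outlet or at the end, in percent of the substrate put in ("none" if the first two lie within 2 percentage points) (Thursday's / Saturday's / Wednesday's / Tuesday's / none)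
2. amount of intermediate at the outlet or at the end, in percent of the substrate put in, Thursday's
3. amount of intermediate at the outlet or at the end, in percent of the substrate put in, Saturday's
4. amount of intermediate at the outlet or at the end, in percent of the substrate put in, Wednesday's
5. amount of intermediate at the outlet or at the end, in percent of the substrate put in, Tuesday's

Two times matter. The first is the fill time: the south-east run already held 6.7% of intermediate at 0.417 h, so I take that as its scale. The second comes from the west run, where intermediate falls from 8.9% at 1.50 h to 3.8% at 12.0 h. Treated as a pseudo-first-order decay, that gives 12.3 h for the loss time τ, the span in which intermediate shrinks to 36.8% of itself.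

Their ratio is about 29.5. Filling is much quicker than losing, so I treat a portion of substrate as filling at once and then decaying; this estimate also takes τ as constant, an assumption of mine, and then asks how long the portion has sat.

My own reckoning follows. In Wednesday's flask and Saturday's tube everything sits 20 h, and S decayed over that time gives 2.08%. Tuesday's tank, S divided by one plus its average stay over τ, gives 4.00%. Thursday's dosing, each portion decaying from its entry, gives 4.25%. The top two lie within 2 percentage points, so I say none.

The forecast gave 2.1% for Thursday's, 1.9% for Saturday's, 1.9% for Wednesday's, 3.6% for Tuesday's and the verdict none, noting “Tank leads batch by only about 1.7 points”, and it parts from me on Thursday's.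

The flasks give 4.63% for Thursday's, 3.24% for Saturday's, 3.24% for Wednesday's and 4.81% for Tuesday's, verdict none.

    substrate + free catalyst ⇌ free catalyst + intermediate (K = 0.110, k = 1500 M⁻¹ h⁻¹)
    partner + second catalyst + intermediate → second catalyst + target (k = 940 M⁻² h⁻¹)
    substrate + partner → uncatalysed product (k = 2.70 M⁻¹ h⁻¹)

Wednesday's stands above my 2.08%. Over its second 10.0 h intermediate went from 4.88% to 3.24%, a loss time of 24.4 h, about twice τ, while partner fell from 49.3% to 32.7% of its charge. The steps that use partner go with its concentration, so I scale τ inversely with partner. A neighbour of Wednesday's with 9.2 mM of partner then has τ of 49.6 h, and S decayed over 20 h gives 7.02%. The computed flask gives 7.86%.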